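Our vessel is closed, stirred and isothermal, and each run starts with equal charges of electrophile and nucleophile.

| setting | cedar | larch | oak | delta | alpha |
|---|---|---|---|---|---|
| electrophile | 0.50 M | 0.50 M | 0.50 M | 0.50 M | 0.50 M |
| nucleophile | 0.50 M | 0.50 M | 0.50 M | 0.500 M | 0.500 M |
| free base | 0.49 M | 0.72 M | 0.70 M | 0.500 M | 1.00 M |
| remark | run made earlier | run made earlier | run made earlier |  |  |
| time |  |  |  | 4.0 h | 4.0 h |

| run | time / min | electrophile / % | product / % |
|---|---|---|---|
| cedar | 25.0 | 57.0 | 43.1 |
| cedar | 50.0 | 48.5 | 46.7 |
| cedar | 80.0 | 44.0 | 50.7 |
| cedar | 90.0 | 42.6 | 52.6 |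
| cedar | 120 | 40.2 | 53.8 |
| larch | 10.0 | 72.0 | 30.1 |
| larch | 30.0 | 55.2 | 40.6 |
| larch | 60.0 | 45.4 | 49.4 |
| larch | 80.0 | 43.5 | 49.9 |
| larch | 120 | 42.1 | 52.2 |
| oak | 10.0 | 70.8 | 28.2 |
| oak | 30.0 | 55.4 | 42.6 |
| oak | 60.0 | 45.2 | 49.9 |
| oak | 80.0 | 41.9 | 52.3 |
| oak | 120 | 39.1 | 52.9 |

(each reading ± 1 percentage point)

- the analysis behind the earlier runs scatters by 1 percentage point, standard deviation
- what has gone from electrophile into another species counts as reacted, even if it can come back

1. part of the electrophile that has reacted at the end, delta
2. part of the electrophile that has reacted at the end, alpha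
3. what raising the concentration of free base from its lowest to its highest value here does to the part of the electrophile that has reacted (changes below 5 percentage points count as none) (it falls / no change / it rises)

Take the oak run in slow motion. In the first instants the electrophile drops to 70.8% within 10.0 min. By 60.0 min it stands at 45.2%, with product at 49.9%. At the end of the oak run it creeps from 41.9% to 39.1% between 80.0 min and 120 min, so on these scattered readings the first stretch runs roughly 41.7 times faster than the last.

Yet the electrophile is not short: on average 40.5% of it remains at the last reading of the three runs. So we bet on the nucleophile side as what slows the flask, though these readings do not prove it. Product at the last reading averages 0.530 per nucleophile charged. We call this the load, c(product) over c(nucleophile) as charged.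

Product at the last reading of cedar, with 0.49 M of free base, and of larch, with 0.72 M, differs by 1.6 percentage points, against a scatter of 1 point. So we expect no change, although the 1.00 M in alpha lies above the tested range.

Our reckoning is the same for delta and alpha. The mean reacted part is 59.5% at 120 min. Larch and oak creep by 2.1 points over their last interval. A steady creep reaches 65.8% at 4.0 h, but the creep is slowing, so we take the middle, 62.7%.

The forecast gave 62.5% for delta, 65% for alpha and no change, noting that “the curves overlap within scatter”.

The flask gives 65.7% for delta and 64.9% for alpha, which is no change, a shift of −0.81 points.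

    electrophile + nucleophile → acid set free + product (k = 0.100 M⁻¹ min⁻¹)
    nucleophile + acid set free ⇌ protonated nucleophile, settled at all times (K = 8900 M⁻¹)
    acid set free + free base ⇌ salt of the base (K = 14000 M⁻¹, k = 0.0550 M⁻¹ min⁻¹)
    electrophile + acid set free ⇌ idle adduct, settled at all times (K = 63.0 M⁻¹)

In alpha at 4.00 h, product stands at 56.7%, a load of 0.567, above the 0.530 read at 120 min. Unbound nucleophile, the limiting reagent, is down to 1.3% of its charge in alpha, less than the 35% of the electrophile still unbound, while 0.210 M sits as protonated nucleophile. The neighbour flask is alpha with 0.30 M of electrophile, and the load read at 120 min gives 88.3% product there. At 4.00 h the neighbour flask holds 83.2%, a load of 0.499, with 84.7% of its electrophile reacted.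

Readings and results were generated by integration from invented constants; scatter was added.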